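**Plan**

- Retrosynthetic cuts: the ring A oxygens (2β,3β-epoxide ← 1β-hydroxy-2-ene ← 1-ketone); ring D at C13–C16; ring C at C12–C13; ring B at C8–C9; the lactone C10–O bond (back to a C9=C10 alkene and the C19 acid); ring A at C2–C3 and C4–C5 (Diels–Alder); the side chain at C5–C6 and C6–C8 (two Michael additions).
- Forward order: acyclic malonate 7 → ring A (step 4) → C9=C10 alkene (step 6) → 19,10-lactone with iodine on C9 (step 9) → ring B (step 10) → ring C (step 12) → ring D (step 13) → ring A oxygenation (steps 14–19).
- Enabling feature: C9 lies between the lactone-bearing bridgehead C10 of ring A and C11, and is four bonds (C9–C10–C5–C6–C8) from C8, the β-carbon of a C8=C14 unsaturated ester. A C9 radical therefore closes ring B 5-exo and makes C8 quaternary, and the two arms left on C8 (C14–C13 ester, C15–C17 propargyl) later become rings C and D.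
- Stereochemistry: C4 and C5 (absolute) from a catalytic asymmetric Diels–Alder reaction; C10 from intramolecular lactonisation; C9 and C8 from the key step (chair transition state on the lactone-bridged ring A); C6 by equilibration; C13 by ring constraint; C1 by equatorial hydride delivery; C2 and C3 by 1β-hydroxyl-directed epoxidation.

Key step: step 10

Remark: gibberellane numbering (C7 = ring B carboxyl carbon, C19 = lactone carbonyl) and the α/β descriptors of the usual gibberellin drawing are used for every intermediate. Centres and alkenes formed as converging mixtures carry no descriptor in the SMILES (C8=C14 geometry in 6–8, 10 and 14–19; C9 and C10 in 14 and 15; C9 in 19; C6 in 21; C12 in 23; C2 in 28 and 29).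

Remark: the catalyst enantiomer in step 4 is assumed to be the (R)-proline-derived one, chosen so that the diene adds to the Cα-si face of methacrolein; the antipode would be taken if the sense proved opposite.

**Route**

Step 1
Reactants: 1 methyl prop-2-ynoate; 2 3-bromo-1-(trimethylsilyl)prop-1-yne
Product: 3 methyl 6-(trimethylsilyl)hexa-2,5-diynoate
Conditions: CuI (0.2 equiv), NaI (0.2 equiv), K2CO3 (1.5 equiv), DMF, 0 °C → rt
Reagents that add atoms: none
Why: Copper-acetylide substitution of the propargylic bromide (copper-mediated alkyne–propargyl halide coupling) joins the C13–C14 ynoate to the C15–C17 propargyl unit at C8 under a base too mild to isomerise the skipped diyne; no stereocentre is formed.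

Step 2
Reactants: 3 methyl 6-(trimethylsilyl)hexa-2,5-diynoate; 4 dimethyl malonate; 5 but-3-yn-2-one
Product: 7 trimethyl (4E)-6-oxo-2-[3-(trimethylsilyl)prop-2-yn-1-yl]hepta-1,4-diene-1,3,3-tricarboxylate, via vinylmalonate 6 (not isolated)
Conditions: 4 + 3, Cs2CO3 (0.1 equiv), MeCN, 0 °C → rt; then 5, 0 °C → rt
Reagents that add atoms: none
Why: Two consecutive base-catalysed Michael additions: the malonate carbanion (C6) adds to C8 of the ynoate, and the resulting vinylogous malonate anion, whose charge sits mainly on the diester carbon (as in the classical α-alkylation of propene-1,1,3-tricarboxylates), adds through C6 to butynone (C5), the enone equilibrating to E; no stereocentre is formed.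

Step 3
Reactants: 7 trimethyl (4E)-6-oxo-2-[3-(trimethylsilyl)prop-2-yn-1-yl]hepta-1,4-diene-1,3,3-tricarboxylate
Product: 8 trimethyl (4E)-6-[(tert-butyldimethylsilyl)oxy]-2-[3-(trimethylsilyl)prop-2-yn-1-yl]hepta-1,4,6-triene-1,3,3-tricarboxylate
Conditions: TBSOTf, Et3N, CH2Cl2, −78 → 0 °C
Reagents that add atoms: tert-butyldimethylsilyl trifluoromethanesulfonate, CC(C)(C)[Si](C)(C)OS(=O)(=O)C(F)(F)F
Why: Soft enolisation (silyl triflate/amine) of the methyl ketone, the only enolisable carbonyl because C6 is quaternary, gives the 2-silyloxy diene C2=C1–C10=C5.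

Step 4
Reactants: 8 trimethyl (4E)-6-[(tert-butyldimethylsilyl)oxy]-2-[3-(trimethylsilyl)prop-2-yn-1-yl]hepta-1,4,6-triene-1,3,3-tricarboxylate; 9 2-methylprop-2-enal (methacrolein)
Product: 10 ring A aldehyde (4α-formyl 4β-methyl 5β-H silyl enol ether)
Conditions: (R)-3,3-diphenyl-1-(2-methylphenyl)tetrahydro-1H,3H-pyrrolo[1,2-c][1,3,2]oxazaborole (0.2 equiv) + HN(SO2CF3)2 (0.18 equiv), CH2Cl2, −78 → −20 °C
Reagents that add atoms: none
Why: Lewis-acid-catalysed Diels–Alder reaction (chiral oxazaborolidinium catalysis): the 2-silyloxy group and the terminal alkyl group of the diene both steer C5 to the substituted carbon C4 of the enal, the endo transition state puts the formyl group cis to the C5 side chain, and the catalyst blocks one face of the coordinated enal, which fixes C4 and C5 absolutely.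

Step 5
Reactants: 11 prop-2-enal (acrolein); 12 sodium benzenesulfinate
Product: 13 3-(phenylsulfonyl)propanal
Conditions: AcOH, THF/H2O, 0 °C → rt
Reagents that add atoms: none
Why: Conjugate (sulfa-Michael) addition of the sulfinate through sulfur to acrolein under buffered acidic conditions; no stereocentre is formed.

Step 6
Reactants: 10 ring A aldehyde; 13 3-(phenylsulfonyl)propanal
Product: 16 (E)-enone aldehyde (1-oxo 10(9)-ene), via aldol 14 (not isolated), via mesylate 15 (not isolated)
Conditions: TiCl4, CH2Cl2, −78 °C; crude aldol: MsCl, Et3N, CH2Cl2, 0 °C; then DBU (1.1 equiv), 0 °C, short contact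
Reagents that add atoms: none
Why: Mukaiyama aldol addition of the regiodefined silyl enol ether through C10 to the unhindered aldehyde 13 (the neopentyl C19 aldehyde is too crowded to compete), then mesylation and base-induced β-elimination through the ketone enolate give the conjugated alkylidene ketone; the C9/C10 epimers of the aldol converge, the alkene geometry is immaterial later, and the brief cold exposure to base leaves the C8=C14 enoate in conjugation.

Step 7
Reactants: 16 (E)-enone aldehyde
Product: 17 enone C19 acid
Conditions: NaClO2, NaH2PO4, 2-methylbut-2-ene, t-BuOH/H2O, 0 °C → rt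
Reagents that add atoms: sodium chlorite, [Na+].[O-]Cl=O
Why: Pinnick (chlorite) oxidation converts the non-enolisable C19 aldehyde into the acid without touching enone, enoate or alkyne; no new stereocentre.

Step 8
Reactants: 17 enone C19 acid
Product: 18 1α-hydroxy 10(9)-ene C19 acid
Conditions: NaBH4, CeCl3·7H2O, MeOH, −40 °C
Reagents that add atoms: none
Why: Luche 1,2-reduction turns the enone into an electron-rich allylic-alcohol alkene fit for iodonium formation; hydride is expected anti to the pseudo-axial C5 side chain (1α-OH), and C1 is re-oxidised in step 14, so its configuration is immaterial.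

Step 9
Reactants: 18 1α-hydroxy 10(9)-ene C19 acid
Product: 19 C9 iodo 19,10-lactone
Conditions: I2, NaHCO3, MeCN/H2O, 0 °C, dark
Reagents that add atoms: iodine, II
Why: Iodolactonisation: reversible iodonium formation on C9=C10 and 5-exo attack of the C19 carboxylate at the more substituted C10, which is possible only from the α face, sets the α C10–O bond of the bridged lactone, while iodine lands on C9 as either epimer.

Step 10
Reactants: 19 C9 iodo 19,10-lactone
Product: 20 ring A/B lactone triester
Conditions: Bu3SnH (1.3 equiv, syringe pump), Et3B (0.3 equiv), air, toluene, rt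
Reagents that add atoms: none
Why: Et3B/O2 starts a tin-radical chain in which Bu3Sn• takes iodine from C9; the planar secondary C9 radical (the same from either C9 epimer of 19) adds to C8, the β-carbon of the C8=C14 unsaturated ester, and the C14 α-ester radical is quenched by Bu3SnH. The closest known reaction type is the 5-exo-trig cyclisation of an alkyl radical onto a β,β-disubstituted acrylate that creates a quaternary carbon (intramolecular Giese reaction). Ring B (C5–C6–C8–C9–C10) closes in the 5-exo-trig mode through the chain C9–C10–C5–C6–C8, attack at C14 (6-endo) being disfavoured by polarity. C9 and C8 are set in a chair-like Beckwith–Houk transition state on the rigid lactone-bridged ring A: C11 on C9 and the acrylate carbon C14 lie pseudo-equatorial on the α face, away from C1, while the C9 hydrogen and the propargyl carbon C15 lie pseudo-axial on the β face syn to the C5 hydrogen, which gives 9β-H and C8 with C14 α and C15 β. The step needs exo closure, cyclisation ahead of reduction of the C9 radical and one face of the acceptor; these are secured by the nucleophilic radical/electron-poor β-carbon pairing, the gem-diester at C6 (Thorpe–Ingold effect, no epimerisable C6–H), slow addition of Bu3SnH at room temperature and the conformationally locked bicyclic lactone.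

Step 11
Reactants: 20 ring A/B lactone triester
Product: 21 ring A/B lactone C7 monoester (C6 epimers)
Conditions: LiCl, H2O, DMSO, 150 °C
Reagents that add atoms: none
Why: Krapcho dealkoxycarbonylation: chloride demethylates one ester of the activated gem-diester and the carboxylate loses CO2, the isolated methyl ester, lactone, sulfone and silyl alkyne being inert; C6 becomes CH as a mixture that is equilibrated in step 12.

Step 12
Reactants: 21 ring A/B lactone C7 monoester
Product: 23 ring C β-keto sulfone, via terminal alkyne 22 (not isolated)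
Conditions: t-BuOK (3.5 equiv), t-BuOH/THF, 0 °C → rt; AcOH quench
Reagents that add atoms: none
Why: Alkoxide cleaves the alkynyl silane and equilibrates C6 to the less hindered 6β-ester (trans to C4), and the C12 sulfonyl carbanion acylates the unhindered C13 ester on the α face (Dieckmann-type sulfone acylation, driven by the β-keto sulfone enolate), closing ring C cis-fused because C11 and C14 are both α, whereas attack on the C7 ester would need a strained bridged ring; C12 is an inconsequential mixture.

Step 13
Reactants: 23 ring C β-keto sulfone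
Product: 25 tetracyclic 1α,13-diol methyl ester, via ketone 24 (not isolated)
Conditions: SmI2 (8 equiv), HMPA, t-BuOH, THF, 0 °C → rt
Reagents that add atoms: none
Why: Samarium diiodide first cleaves the C12–S bond of the β-keto sulfone, then forms the C13 ketyl, which adds 5-exo-dig to the propargyl alkyne at C16 (reductive ketone–alkyne cyclisation, the established way to the bicyclo[3.2.1]octane of gibberellins and kauranes); the bridged ring allows only one configuration at C13 and delivers the 13-OH and the 16-methylene together.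

Step 14
Reactants: 25 tetracyclic 1α,13-diol methyl ester
Product: 26 tetracyclic 1-ketone methyl ester
Conditions: Dess–Martin periodinane, CH2Cl2, rt
Reagents that add atoms: none
Why: Dess–Martin oxidation of the secondary C1 alcohol; the tertiary 13-OH cannot be oxidised.

Step 15
Reactants: 26 tetracyclic 1-ketone methyl ester
Product: 28 2-(phenylselanyl) 1-ketone 13-O-triethylsilyl ether, via bis-silyl enol ether 27 (not isolated)
Conditions: TESOTf (2.5 equiv), Et3N, CH2Cl2, −78 → 0 °C; then PhSeCl, −78 °C
Reagents that add atoms: triethylsilyl trifluoromethanesulfonate, CC[Si](CC)(CC)OS(=O)(=O)C(F)(F)F; benzeneselenenyl chloride, Cl[Se]c1ccccc1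
Why: The silyl triflate/amine pair silylates the 13-OH and enolises the ketone towards C2 (C10 is quaternary), and the silyl enol ether is selenenylated by PhSeCl far faster than the 16-alkene; both C2 epimers serve.

Step 16
Reactants: 28 2-(phenylselanyl) 1-ketone 13-O-triethylsilyl ether
Product: 30 1β-hydroxy 2-ene methyl ester 13-O-triethylsilyl ether, via hydroxy selenide 29 (not isolated)
Conditions: LiBH(s-Bu)3 (L-Selectride), THF, −78 °C; then pyridine, 30% H2O2, 0 °C → rt
Reagents that add atoms: none
Why: The bulky borohydride attacks C1 equatorially from the α side, as in the reduction of 3-oxo gibberellins, to give the axial 1β-alcohol, and the selenoxide formed on oxidative work-up undergoes syn-elimination away from the carbinol carbon (towards C3) to give the 2-ene allylic alcohol.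

Step 17
Reactants: 30 1β-hydroxy 2-ene methyl ester 13-O-triethylsilyl ether
Product: 31 1β-hydroxy 2-ene 7-acid 13-O-triethylsilyl ether
Conditions: LiSPr, HMPA, rt; then 1 M HCl to pH 3, 0 °C
Reagents that add atoms: none
Why: SN2 demethylation of the hindered C7 methyl ester by thiolate (the standard method for gibberellin methyl esters) spares the lactone, the silyl ether and the C6 configuration.

Step 18
Reactants: 31 1β-hydroxy 2-ene 7-acid 13-O-triethylsilyl ether
Product: 32 13-O-triethylsilyl ether of the target
Conditions: VO(acac)2 (0.05 equiv), t-BuOOH, CH2Cl2, 0 °C → rt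
Reagents that add atoms: tert-butyl hydroperoxide, CC(C)(C)OO
Why: Vanadium-catalysed hydroxyl-directed epoxidation delivers oxygen syn to the axial 1β-OH on the unhindered β face (2β,3β-epoxide), while the silylated 13-OH cannot direct attack on the 16-alkene.

Step 19
Reactants: 32 13-O-triethylsilyl ether of the target
Product: 33 target gibberellin
Conditions: Bu4NF, AcOH, THF, 0 °C → rt
Reagents that add atoms: none
Why: Fluoride removes the tertiary triethylsilyl ether under buffered conditions that leave epoxide, lactone and alkene untouched.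

**Compound list**

1 | methyl prop-2-ynoate | C#CC(=O)OC | starting material
2 | 3-bromo-1-(trimethylsilyl)prop-1-yne | C[Si](C)(C)C#CCBr | starting material
3 | methyl 6-(trimethylsilyl)hexa-2,5-diynoate | COC(=O)C#CCC#C[Si](C)(C)C | intermediate
4 | dimethyl malonate | COC(=O)CC(=O)OC | starting material
5 | but-3-yn-2-one | CC(=O)C#C | starting material
6 | vinylmalonate: trimethyl 2-[3-(trimethylsilyl)prop-2-yn-1-yl]prop-1-ene-1,3,3-tricarboxylate (E/Z mixture) | COC(=O)C=C(CC#C[Si](C)(C)C)C(C(=O)OC)C(=O)OC | intermediate (not isolated)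
7 | trimethyl (4E)-6-oxo-2-[3-(trimethylsilyl)prop-2-yn-1-yl]hepta-1,4-diene-1,3,3-tricarboxylate (C8=C14 geometry mixed) | CC(=O)/C=C/C(C(=O)OC)(C(=O)OC)C(CC#C[Si](C)(C)C)=CC(=O)OC | intermediate
8 | trimethyl (4E)-6-[(tert-butyldimethylsilyl)oxy]-2-[3-(trimethylsilyl)prop-2-yn-1-yl]hepta-1,4,6-triene-1,3,3-tricarboxylate | C=C(O[Si](C)(C)C(C)(C)C)/C=C/C(C(=O)OC)(C(=O)OC)C(CC#C[Si](C)(C)C)=CC(=O)OC | intermediate
9 | 2-methylprop-2-enal (methacrolein) | CC(=C)C=O | starting material
10 | ring A aldehyde: 1-(tert-butyldimethylsilyloxy)cyclohex-1(10)-ene with 4β-methyl, 4α-formyl (C19) and, at C5 (5β-H), the chain C6(CO2Me)2–C8(CH2C≡CSiMe3)=C14H–C13O2Me | O=C[C@]1(C)CCC(O[Si](C)(C)C(C)(C)C)=C[C@@H]1C(C(=O)OC)(C(=O)OC)C(CC#C[Si](C)(C)C)=CC(=O)OC | intermediate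
11 | prop-2-enal (acrolein) | C=CC=O | starting material
12 | sodium benzenesulfinate | [Na+].[O-]S(=O)c1ccccc1 | starting material
13 | 3-(phenylsulfonyl)propanal | O=CCCS(=O)(=O)c1ccccc1 | intermediate
14 | aldol: 1-ketone of 10 carrying C9H(OH)–CH2CH2SO2Ph on C10 (C9, C10 epimers) | O=C[C@]1(C)CCC(=O)C(C(O)CCS(=O)(=O)c2ccccc2)[C@@H]1C(C(=O)OC)(C(=O)OC)C(CC#C[Si](C)(C)C)=CC(=O)OC | intermediate (not isolated)
15 | mesylate: C9 methanesulfonate of 14 | O=C[C@]1(C)CCC(=O)C(C(OS(C)(=O)=O)CCS(=O)(=O)c2ccccc2)[C@@H]1C(C(=O)OC)(C(=O)OC)C(CC#C[Si](C)(C)C)=CC(=O)OC | intermediate (not isolated)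
16 | (E)-enone aldehyde: 1-oxo, C10=C9H–CH2CH2SO2Ph, 4α-formyl, 4β-methyl, 5β-H | O=C[C@]1(C)CCC(=O)/C(=C/CCS(=O)(=O)c2ccccc2)[C@@H]1C(C(=O)OC)(C(=O)OC)C(CC#C[Si](C)(C)C)=CC(=O)OC | intermediate
17 | enone C19 acid (4α-carboxy analogue of 16) | OC(=O)[C@]1(C)CCC(=O)/C(=C/CCS(=O)(=O)c2ccccc2)[C@@H]1C(C(=O)OC)(C(=O)OC)C(CC#C[Si](C)(C)C)=CC(=O)OC | intermediate
18 | 1α-hydroxy 10(9)-ene C19 acid | OC(=O)[C@]1(C)CC[C@H](O)/C(=C/CCS(=O)(=O)c2ccccc2)[C@@H]1C(C(=O)OC)(C(=O)OC)C(CC#C[Si](C)(C)C)=CC(=O)OC | intermediate
19 | C9 iodo 19,10-lactone: 19,10-lactone (10α-O) of ring A, 1α-OH, C10 carrying C9H(I)–CH2CH2SO2Ph (C9 epimers), C5 side chain as in 10 | O=C1O[C@@]2(C(I)CCS(=O)(=O)c3ccccc3)[C@@H](O)CC[C@]1(C)[C@H]2C(C(=O)OC)(C(=O)OC)C(CC#C[Si](C)(C)C)=CC(=O)OC | intermediate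
20 | ring A/B lactone triester: 1α-OH, C6 gem-dimethyl ester, C8 with α-CH2CO2Me (C14, C13) and β-CH2C≡CSiMe3 (C15–C17), 9β-H with α-CH2CH2SO2Ph (C11, C12) | O=C1O[C@@]23[C@@H](O)CC[C@]1(C)[C@H]2C(C(=O)OC)(C(=O)OC)[C@](CC(=O)OC)(CC#C[Si](C)(C)C)[C@H]3CCS(=O)(=O)c4ccccc4 | intermediate
21 | ring A/B lactone C7 monoester (C6 epimers) | O=C1O[C@@]23[C@@H](O)CC[C@]1(C)[C@H]2C(C(=O)OC)[C@](CC(=O)OC)(CC#C[Si](C)(C)C)[C@H]3CCS(=O)(=O)c4ccccc4 | intermediate
22 | terminal alkyne: desilylated, C6-equilibrated 21 with 6β-ester | O=C1O[C@@]23[C@@H](O)CC[C@]1(C)[C@H]2[C@H](C(=O)OC)[C@](CC(=O)OC)(CC#C)[C@H]3CCS(=O)(=O)c4ccccc4 | intermediate (not isolated)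
23 | ring C β-keto sulfone: rings A, B, C and lactone, 13-oxo, 12-phenylsulfonyl (C12 epimers), 8β-propargyl, 1α-OH, 6β-CO2Me | O=C1O[C@@]23[C@@H](O)CC[C@]1(C)[C@H]2[C@H](C(=O)OC)[C@@]4(CC#C)CC(=O)C(S(=O)(=O)c5ccccc5)C[C@@H]34 | intermediate
24 | ketone: desulfonylated 23 | O=C1O[C@@]23[C@@H](O)CC[C@]1(C)[C@H]2[C@H](C(=O)OC)[C@@]4(CC#C)CC(=O)CC[C@@H]34 | intermediate (not isolated)
25 | tetracyclic 1α,13-diol methyl ester: rings A–D, 1α,13-dihydroxy, 16-ene, 19,10-lactone, 7-methyl ester, C2 and C3 saturated | C=C1C[C@]23C[C@@]1(O)CC[C@H]2[C@@]12OC(=O)[C@@](C)([C@H]1[C@@H]3C(=O)OC)CC[C@@H]2O | intermediate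
26 | tetracyclic 1-ketone methyl ester: 1-oxo analogue of 25 | C=C1C[C@]23C[C@@]1(O)CC[C@H]2[C@@]12OC(=O)[C@@](C)([C@H]1[C@@H]3C(=O)OC)CCC2=O | intermediate
27 | bis-silyl enol ether: 13-O-triethylsilyl 1-(triethylsilyloxy)-1-ene of 26 | C=C1C[C@]23C[C@@]1(O[Si](CC)(CC)CC)CC[C@H]2[C@@]12OC(=O)[C@@](C)([C@H]1[C@@H]3C(=O)OC)CC=C2O[Si](CC)(CC)CC | intermediate (not isolated)
28 | 2-(phenylselanyl) 1-ketone 13-O-triethylsilyl ether (7-methyl ester, C2 epimers) | C=C1C[C@]23C[C@@]1(O[Si](CC)(CC)CC)CC[C@H]2[C@@]12OC(=O)[C@@](C)([C@H]1[C@@H]3C(=O)OC)CC([Se]c4ccccc4)C2=O | intermediate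
29 | hydroxy selenide: 1β-hydroxy-2-(phenylselanyl) analogue of 28 | C=C1C[C@]23C[C@@]1(O[Si](CC)(CC)CC)CC[C@H]2[C@@]12OC(=O)[C@@](C)([C@H]1[C@@H]3C(=O)OC)CC([Se]c4ccccc4)[C@H]2O | intermediate (not isolated)
30 | 1β-hydroxy 2-ene methyl ester 13-O-triethylsilyl ether | C=C1C[C@]23C[C@@]1(O[Si](CC)(CC)CC)CC[C@H]2[C@@]12OC(=O)[C@@](C)([C@H]1[C@@H]3C(=O)OC)C=C[C@H]2O | intermediate
31 | 1β-hydroxy 2-ene 7-acid 13-O-triethylsilyl ether | C=C1C[C@]23C[C@@]1(O[Si](CC)(CC)CC)CC[C@H]2[C@@]12OC(=O)[C@@](C)([C@H]1[C@@H]3C(=O)O)C=C[C@H]2O | intermediate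
32 | 13-O-triethylsilyl ether of the target (1β-hydroxy-2β,3β-epoxide, 7-acid) | C=C1C[C@]23C[C@@]1(O[Si](CC)(CC)CC)CC[C@H]2[C@@]12OC(=O)[C@@](C)([C@H]1[C@@H]3C(=O)O)[C@H]1O[C@H]1[C@H]2O | intermediate
33 | target gibberellin: 1β,13-dihydroxy-2β,3β-epoxy, 16-ene, 19,10-lactone, 7-acid | C=C1C[C@]23C[C@@]1(O)CC[C@H]2[C@@]12OC(=O)[C@@](C)([C@H]1[C@@H]3C(=O)O)[C@H]1O[C@H]1[C@H]2O | target

**Step count and risks**

Total step count: 19. Longest linear sequence: 18 steps (steps 1–4 and 6–19; step 5 is a one-step branch).

Steps most likely to fail: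

Step 10. The C9 radical may be reduced by the stannane before it adds to the crowded C8 (flanked by the quaternary C6), or a 1,2-shift of the lactone acyloxy group may intervene. The fallback closes ring B before the lactone and from a delocalised radical. It sets out from 17: Bu3SnH (2.5 equiv) with Et3B/air in benzene at rt should convert the enone into its allylic O-stannyl ketyl, whose β-carbon C9 adds 5-exo to C8 of the enoate (reductive coupling of the β-carbons of two tethered electron-poor alkenes). This allylic radical takes hydrogen from the stannane much more slowly than the localised secondary radical of step 10, and acidic work-up of the tin enolate and tin carboxylate gives the ring A/B keto acid F1, drawn with the C8 and C9 configurations that are needed. PhI(OH)OTs in CH2Cl2 at rt then lactonises this 5-oxo carboxylic acid oxidatively through the more substituted C1=C10 enol, the carboxylate reaching C10 only from the α face, and gives the 1-oxo lactone F2, at which stage any C8 or C9 stereoisomers would be removed. NaBH4 in MeOH at −20 °C delivers hydride axially and gives the equatorial 1α-alcohol 20, where the route is rejoined.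

Step 4. The bulky diene may react sluggishly with the α-substituted enal, and endo or facial selectivity may be poor. The fallback makes the quaternary C4 by enolate alkylation under substrate control instead of in the cycloaddition. It sets out from 8: the catalyst of step 4 (the enantiomer that leads to 5β-H) with the unhindered, strongly endo-selective dienophile 11 gives the desmethyl aldehyde F3, whose C4 configuration is immaterial. t-BuOK (1.05 equiv) and MeI in THF at −78 → 0 °C remove the aldehyde α-hydrogen, the most acidic C–H of this compound, and methylate the enolate on the face away from the C5 side chain, which places the formyl group cis to that chain and gives 10, where the route is rejoined.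

Step 2. The ambident anion of 6 may add through C14 instead of the diester carbon, or the crowded quaternary carbon may fail to form. The fallback uses deconjugative α-functionalisation of an alkylidene malonate, in which only the diester carbon is stabilised. It sets out from 4: Knoevenagel condensation with commercially available (2-methyl-1,3-dioxolan-2-yl)acetaldehyde (piperidinium acetate, toluene, reflux) gives the alkylidene malonate F4. NaH in THF followed by ynoate 3 gives, by attack of the deconjugated anion through its malonate carbon, the ketal F5. Pyridinium p-toluenesulfonate in aqueous acetone unmasks the ketone, now conjugated with the C5=C10 alkene, and gives 7, where the route is rejoined.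

Further compounds
F1 | step 10 | ring A/B keto acid: 1-oxo, C10–H (either epimer), 4α-carboxy, C6 gem-dimethyl ester, C8 with α-CH2CO2Me and β-CH2C≡CSiMe3, 9β-H with α-CH2CH2SO2Ph | OC(=O)[C@]1(C)CCC(=O)C2[C@@H]1C(C(=O)OC)(C(=O)OC)[C@](CC(=O)OC)(CC#C[Si](C)(C)C)[C@H]2CCS(=O)(=O)c3ccccc3
F2 | step 10 | 1-oxo lactone: 1-oxo analogue of 20 | O=C1O[C@@]23C(=O)CC[C@]1(C)[C@H]2C(C(=O)OC)(C(=O)OC)[C@](CC(=O)OC)(CC#C[Si](C)(C)C)[C@H]3CCS(=O)(=O)c4ccccc4
F3 | step 4 | desmethyl aldehyde: analogue of 10 lacking the C4 methyl (C4 epimers) | O=CC1CCC(O[Si](C)(C)C(C)(C)C)=C[C@@H]1C(C(=O)OC)(C(=O)OC)C(CC#C[Si](C)(C)C)=CC(=O)OC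
F4 | step 2 | alkylidene malonate: dimethyl 2-[2-(2-methyl-1,3-dioxolan-2-yl)ethylidene]malonate | COC(=O)C(=CCC1(C)OCCO1)C(=O)OC
F5 | step 2 | ketal: trimethyl (4E)-5-(2-methyl-1,3-dioxolan-2-yl)-2-[3-(trimethylsilyl)prop-2-yn-1-yl]penta-1,4-diene-1,3,3-tricarboxylate | COC(=O)C=C(CC#C[Si](C)(C)C)C(C(=O)OC)(C(=O)OC)/C=C/C1(C)OCCO1
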